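**Retrosynthetic overview**
- The strategy rests on the benzene ring that carries OH on C2', C4' and C6' and the chain carbonyl on C1'. This alternating oxygenation around an acyl-bearing carbon is the pattern of a linear tetraketide (the C20 acyl unit plus three acetate units) folded onto itself.
- The last disconnection is the Si–O bond at C15. Before it, the ring bond C1'–C2' is cut, which is C6–C1 of a methyl 3,5,7-trioxoalkanoate; this Claisen closure and aromatisation forms the only ring, in the penultimate step.
- The triketo ester is cut at C7–C6 into the Weinreb amide of the silylated C20 hydroxy acid and the trianion of methyl 3,5-dioxohexanoate, which comes from dehydroacetic acid.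
- The C15 stereocentre and the 11Z,13E-diene come from 15-lipoxygenase oxygenation of EPA.

Key step: step 6

Remark: the single stereocentre (C15 of the C20 chain) is read from the SMILES as S with 5Z,8Z,11Z,13E,17Z alkenes, which is what soybean 15-lipoxygenase delivers from EPA. All polyene intermediates are to be handled cold, under argon and away from light.

**Step 1**
Reactants: 1 (5Z,8Z,11Z,14Z,17Z)-icosa-5,8,11,14,17-pentaenoic acid (EPA)
Product: 3 (5Z,8Z,11Z,13E,15S,17Z)-15-hydroxyicosa-5,8,11,13,17-pentaenoic acid, via 15S-hydroperoxy acid 2 (not isolated)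
Conditions: soybean 15-lipoxygenase (type I-B), O2, 0.1 M Na borate pH 9.0, 0–4 °C; then NaBH4, 0 °C; acidify to pH 4, extract
Reagents that add atoms: dioxygen, O=O
Why: Enzymatic lipoxygenation removes one hydrogen stereospecifically from bis-allylic C13 and delivers O2 to C15 on the opposite face, which should set 15S and move the 14,15-alkene to 13E; borohydride then reduces the O–O bond without touching the C15–O bond.

**Step 2**
Reactants: 3 (5Z,8Z,11Z,13E,15S,17Z)-15-hydroxyicosa-5,8,11,13,17-pentaenoic acid
Product: 4 (5Z,8Z,11Z,13E,15S,17Z)-15-hydroxy-N-methoxy-N-methylicosa-5,8,11,13,17-pentaenamide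
Conditions: MeNH(OMe)·HCl, EDC·HCl, HOBt, N-methylmorpholine, CH2Cl2, 0 °C → rt
Reagents that add atoms: N,O-dimethylhydroxylamine hydrochloride, CNOC.Cl
Why: Carbodiimide amidation through the benzotriazolyl active ester, which should acylate the amine much faster than the secondary allylic alcohol; C15 is not involved.

**Step 3**
Reactants: 4 (5Z,8Z,11Z,13E,15S,17Z)-15-hydroxy-N-methoxy-N-methylicosa-5,8,11,13,17-pentaenamide
Product: 5 (5Z,8Z,11Z,13E,15S,17Z)-15-(tert-butyldimethylsilyloxy)-N-methoxy-N-methylicosa-5,8,11,13,17-pentaenamide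
Conditions: TBSCl, imidazole, DMF, 0 °C → rt
Reagents that add atoms: tert-butyldimethylsilyl chloride, CC(C)(C)[Si](C)(C)Cl
Why: Imidazole-promoted O-silylation forms only an O–Si bond, so the 15S configuration is retained and the doubly allylic carbinol is masked for the two polyanion steps.

**Step 4**
Reactants: 6 dehydroacetic acid (3-acetyl-4-hydroxy-6-methyl-2H-pyran-2-one)
Product: 8 methyl 3,5-dioxohexanoate, via methyl 2-acetyl-3,5-dioxohexanoate 7 (not isolated)
Conditions: Mg(OMe)2, MeOH, reflux; then cold 1 M HCl; distil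
Reagents that add atoms: magnesium methoxide, C[O-].C[O-].[Mg+2]
Why: Lactone methanolysis opens the pyranone to the triacylmethane 7, and retro-Claisen cleavage then removes its acetyl group as methyl acetate while magnesium chelation protects the remaining 3,5-dioxo ester.

**Step 5**
Reactants: 8 methyl 3,5-dioxohexanoate; 5 (5Z,8Z,11Z,13E,15S,17Z)-15-(tert-butyldimethylsilyloxy)-N-methoxy-N-methylicosa-5,8,11,13,17-pentaenamide
Product: 11 methyl (11Z,14Z,17Z,19E,21S,23Z)-21-(tert-butyldimethylsilyloxy)-3,5,7-trioxohexacosa-11,14,17,19,23-pentaenoate, via trilithium methyl 3,5-dioxohexanoate trianion 9 (not isolated), via lithium-chelated tetrahedral adduct 10 (not isolated)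
Conditions: 8 (2 equiv), LDA (3 equiv per 8), THF, 0 °C; then 5 (1 equiv), −78 → −20 °C; AcOH, −78 °C; pH 5 work-up; used at once
Reagents that add atoms: none
Why: C-acylation of a 1,3-dicarbonyl polyanion by a Weinreb amide: the terminal carbanion is the last formed and most nucleophilic site of 9, and the chelated adduct 10 does not collapse before the quench, so the acidic triketone is not present to consume the trianion or to be attacked a second time.

**Step 6**
Reactants: 11 methyl (11Z,14Z,17Z,19E,21S,23Z)-21-(tert-butyldimethylsilyloxy)-3,5,7-trioxohexacosa-11,14,17,19,23-pentaenoate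
Product: 12 (5Z,8Z,11Z,13E,15S,17Z)-15-(tert-butyldimethylsilyloxy)-1-(2,4,6-trihydroxyphenyl)icosa-5,8,11,13,17-pentaen-1-one
Conditions: Mg(OMe)2 (5 equiv), degassed MeOH–THF, Ar, 0 °C → rt; AcOH, 0 °C; pH 5 work-up
Reagents that add atoms: none
Why: Excess magnesium methoxide should convert 11 into a magnesium-chelated polyenolate in which the C5/C7 β-diketone is ionised, so that C6 is the carbanion and the C3, C5 and C7 carbonyls are held as enolate oxygens; C6 adds to the ester carbonyl C1, methoxide leaves, and the 2-acylcyclohexane-1,3,5-trione enolises three times to the arene. The closest known reaction type is the base-mediated Claisen (Dieckmann-type) cyclisation of methyl 3,5,7-trioxoalkanoates to 2-acylphloroglucinols, the laboratory counterpart of the chain folding used by chalcone-synthase-type polyketide synthases. The benzene ring, the only ring formed, closes in the 6-exo-trig mode (6-enolexo attack on the ester C=O) through the new C6–C1 bond. No stereocentre is created, and the silyl ether at C21 and the skipped Z-alkenes lie far from the polyanion and are not expected to react with methoxide at room temperature. The step needs chemoselectivity for C6-to-C1 acylation over aldol closure of C2 onto the C7 ketone (which would give a resorcylate) and over O-acylation to a 4-hydroxy-2-pyranone. The substrate secures this by carrying a methyl ester in anhydrous methoxide (ester exchange is degenerate and no carboxylate, which could only follow the aldol path, can form) and by the greater acidity of the C5/C7 diketone over C2, so that full ionisation removes C7 as an aldol acceptor while the Claisen closure is made irreversible by loss of methoxide and aromatisation.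

**Step 7**
Reactants: 12 (5Z,8Z,11Z,13E,15S,17Z)-15-(tert-butyldimethylsilyloxy)-1-(2,4,6-trihydroxyphenyl)icosa-5,8,11,13,17-pentaen-1-one
Product: 13 (5Z,8Z,11Z,13E,15S,17Z)-15-hydroxy-1-(2,4,6-trihydroxyphenyl)icosa-5,8,11,13,17-pentaen-1-one
Conditions: HF·pyridine, pyridine, THF, 0 °C → rt; pH 7 buffer work-up under Ar
Reagents that add atoms: none
Why: Fluoride-mediated desilylation breaks only the Si–O bond, so 15S is retained, and the pyridine buffer should keep the medium too weakly acidic to ionise the doubly allylic C15–O bond or to disturb the polyphenol.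

**Compound list**
1 | (5Z,8Z,11Z,14Z,17Z)-icosa-5,8,11,14,17-pentaenoic acid (EPA) | CC/C=C\C/C=C\C/C=C\C/C=C\C/C=C\CCCC(=O)O | starting material
2 | (5Z,8Z,11Z,13E,15S,17Z)-15-hydroperoxyicosa-5,8,11,13,17-pentaenoic acid (formed in the flask, not isolated) | CC/C=C\C[C@H](OO)/C=C/C=C\C/C=C\C/C=C\CCCC(=O)O | intermediate
3 | (5Z,8Z,11Z,13E,15S,17Z)-15-hydroxyicosa-5,8,11,13,17-pentaenoic acid | CC/C=C\C[C@H](O)/C=C/C=C\C/C=C\C/C=C\CCCC(=O)O | intermediate
4 | (5Z,8Z,11Z,13E,15S,17Z)-15-hydroxy-N-methoxy-N-methylicosa-5,8,11,13,17-pentaenamide | CC/C=C\C[C@H](O)/C=C/C=C\C/C=C\C/C=C\CCCC(=O)N(C)OC | intermediate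
5 | (5Z,8Z,11Z,13E,15S,17Z)-15-(tert-butyldimethylsilyloxy)-N-methoxy-N-methylicosa-5,8,11,13,17-pentaenamide | CC/C=C\C[C@H](O[Si](C)(C)C(C)(C)C)/C=C/C=C\C/C=C\C/C=C\CCCC(=O)N(C)OC | intermediate
6 | dehydroacetic acid (3-acetyl-4-hydroxy-6-methyl-2H-pyran-2-one) | CC1=CC(O)=C(C(C)=O)C(=O)O1 | starting material
7 | methyl 2-acetyl-3,5-dioxohexanoate (formed in the flask, not isolated) | COC(=O)C(C(C)=O)C(=O)CC(C)=O | intermediate
8 | methyl 3,5-dioxohexanoate | COC(=O)CC(=O)CC(C)=O | intermediate
9 | trilithium trianion of methyl 3,5-dioxohexanoate (formed in the flask, not isolated) | [CH2-]C(=O)[CH-]C(=O)[CH-]C(=O)OC.[Li+].[Li+].[Li+] | intermediate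
10 | trilithium salt of the tetrahedral adduct of 9 with amide 5, hemiaminal carbon unassigned (formed in the flask, not isolated) | CC/C=C\C[C@H](O[Si](C)(C)C(C)(C)C)/C=C/C=C\C/C=C\C/C=C\CCCC([O-])(N(C)OC)CC(=O)[CH-]C(=O)[CH-]C(=O)OC.[Li+].[Li+].[Li+] | intermediate
11 | methyl (11Z,14Z,17Z,19E,21S,23Z)-21-(tert-butyldimethylsilyloxy)-3,5,7-trioxohexacosa-11,14,17,19,23-pentaenoate | CC/C=C\C[C@H](O[Si](C)(C)C(C)(C)C)/C=C/C=C\C/C=C\C/C=C\CCCC(=O)CC(=O)CC(=O)CC(=O)OC | intermediate
12 | (5Z,8Z,11Z,13E,15S,17Z)-15-(tert-butyldimethylsilyloxy)-1-(2,4,6-trihydroxyphenyl)icosa-5,8,11,13,17-pentaen-1-one | CC/C=C\C[C@H](O[Si](C)(C)C(C)(C)C)/C=C/C=C\C/C=C\C/C=C\CCCC(=O)c1c(O)cc(O)cc1O | intermediate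
13 | (5Z,8Z,11Z,13E,15S,17Z)-15-hydroxy-1-(2,4,6-trihydroxyphenyl)icosa-5,8,11,13,17-pentaen-1-one | CC/C=C\C[C@H](O)/C=C/C=C\C/C=C\C/C=C\CCCC(=O)c1c(O)cc(O)cc1O | target

**Step count**
Total: 7 steps. Longest linear sequence: 6 steps (steps 1, 2, 3, 5, 6, 7 from EPA); step 4 is a one-step side branch that joins at step 5.

**Steps most likely to fail**

Step 6. The polyketone may close the wrong way: aldol addition of C2 to the C7 ketone followed by dehydration, or O-acylation of the C5 enol to a pyranone. Methoxide may also cleave the chain by retro-Claisen fragmentation. The fallback abandons ring construction and brings in the arene preformed; it sets out from amide 5 and comes back at 12. Phloroglucinol would be tri-O-allylated (allyl bromide, K2CO3, DMF) to 1,3,5-tris(allyloxy)benzene F1 and brominated (NBS, MeCN, 0 °C) to 2-bromo-1,3,5-tris(allyloxy)benzene F2. Bromine–lithium exchange (n-BuLi, THF, −78 °C) would give 2,4,6-tris(allyloxy)phenyllithium F3, which is added at −78 °C to Weinreb amide 5 to give (5Z,8Z,11Z,13E,15S,17Z)-15-(tert-butyldimethylsilyloxy)-1-[2,4,6-tris(allyloxy)phenyl]icosa-5,8,11,13,17-pentaen-1-one F4. Neutral de-allylation (Pd(PPh3)4 cat., morpholine, THF, rt) should then release the three phenols and give 12.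

Step 5. The strongly basic trianion may remove an α-proton from amide 5 instead of adding to it, and the free triketo ester may cyclise or lactonise during quench and isolation. The fallback keeps the ester end masked as a dioxinone until just before step 6; it sets out from amide 5 and comes back at 11. Commercial 2,2,6-trimethyl-4H-1,3-dioxin-4-one would be deprotonated at the 6-methyl group (LiHMDS, THF, −78 °C) and acetylated (AcCl) to 2,2-dimethyl-6-(2-oxopropyl)-4H-1,3-dioxin-4-one F5. Double deprotonation (LDA, 2 equiv, −78 °C) would give the dilithium dianion of the keto-dioxinone F6, which is acylated at its terminal carbon by 5 to give 6-[(8Z,11Z,14Z,16E,18S,20Z)-18-(tert-butyldimethylsilyloxy)-2,4-dioxotricosa-8,11,14,16,20-pentaenyl]-2,2-dimethyl-4H-1,3-dioxin-4-one F7. Brief heating in toluene with methanol should expel acetone by retro-[4+2] fragmentation to (11Z,14Z,17Z,19E,21S,23Z)-21-(tert-butyldimethylsilyloxy)hexacosa-1,11,14,17,19,23-hexaene-1,3,5,7-tetrone (the acylketene) F8, which methanol captures to give 11 under neutral conditions.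

Step 7. The acidic fluoride source may ionise the doubly allylic C15–O bond (allylic transposition or elimination), and the electron-rich polyphenol may oxidise during a slow deprotection. The fallback removes the deprotection altogether by not silylating; it sets out from hydroxy amide 4 and comes back at 13. Amide 4 would be added to trianion 9, with one further equivalent of 9 to take up the hydroxyl proton, to give methyl (11Z,14Z,17Z,19E,21S,23Z)-21-hydroxy-3,5,7-trioxohexacosa-11,14,17,19,23-pentaenoate F9. Treatment with Mg(OMe)2 in MeOH–THF as in step 6 should then close the ring and give 13 directly.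

**Further compounds**
F1 | step 6 | 1,3,5-tris(allyloxy)benzene | C=CCOc1cc(OCC=C)cc(OCC=C)c1
F2 | step 6 | 2-bromo-1,3,5-tris(allyloxy)benzene | C=CCOc1cc(OCC=C)c(Br)c(OCC=C)c1
F3 | step 6 | 2,4,6-tris(allyloxy)phenyllithium | [Li]c1c(OCC=C)cc(OCC=C)cc1OCC=C
F4 | step 6 | (5Z,8Z,11Z,13E,15S,17Z)-15-(tert-butyldimethylsilyloxy)-1-[2,4,6-tris(allyloxy)phenyl]icosa-5,8,11,13,17-pentaen-1-one | CC/C=C\C[C@H](O[Si](C)(C)C(C)(C)C)/C=C/C=C\C/C=C\C/C=C\CCCC(=O)c1c(OCC=C)cc(OCC=C)cc1OCC=C
F5 | step 5 | 2,2-dimethyl-6-(2-oxopropyl)-4H-1,3-dioxin-4-one | CC(=O)CC1=CC(=O)OC(C)(C)O1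
F6 | step 5 | dilithium dianion of 2,2-dimethyl-6-(2-oxopropyl)-4H-1,3-dioxin-4-one | [CH2-]C(=O)[CH-]C1=CC(=O)OC(C)(C)O1.[Li+].[Li+]
F7 | step 5 | 6-[(8Z,11Z,14Z,16E,18S,20Z)-18-(tert-butyldimethylsilyloxy)-2,4-dioxotricosa-8,11,14,16,20-pentaenyl]-2,2-dimethyl-4H-1,3-dioxin-4-one | CC/C=C\C[C@H](O[Si](C)(C)C(C)(C)C)/C=C/C=C\C/C=C\C/C=C\CCCC(=O)CC(=O)CC1=CC(=O)OC(C)(C)O1
F8 | step 5 | (11Z,14Z,17Z,19E,21S,23Z)-21-(tert-butyldimethylsilyloxy)hexacosa-1,11,14,17,19,23-hexaene-1,3,5,7-tetrone | CC/C=C\C[C@H](O[Si](C)(C)C(C)(C)C)/C=C/C=C\C/C=C\C/C=C\CCCC(=O)CC(=O)CC(=O)C=C=O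
F9 | step 7 | methyl (11Z,14Z,17Z,19E,21S,23Z)-21-hydroxy-3,5,7-trioxohexacosa-11,14,17,19,23-pentaenoate | CC/C=C\C[C@H](O)/C=C/C=C\C/C=C\C/C=C\CCCC(=O)CC(=O)CC(=O)CC(=O)OC
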